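**Assumption:** (2E)-hexadec-2-enal and 3-(trimethylsilyl)prop-2-ynal are bought; the absolute sense of step 1 is assigned from the Houk–List enamine-aldol model, not from experiment.

## Retrosynthetic overview

1. Cut the ester C–O bond: a (3E,4S)-hydroxy enol lactone (alcohol half) and an O-silylated (Z)-γ-keto acid (acyl half).
2. The keto acid is the hydrolysed Z enol lactone, and the Z lactone is the photoisomer of the E lactone, so both halves come from one lactone.
3. The E lactone comes from 5-exo-dig cycloisomerisation of a 3-hydroxypent-4-ynoic acid, itself from oxidation of an α-alkylidene β-hydroxy aldehyde.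
4. That aldehyde comes from a proline-catalysed dienamine aldol/re-conjugation (formal β-alkyl Morita–Baylis–Hillman reaction) of hexadec-2-enal with silylpropynal; this sets the one stereocentre used in both halves.
5. Ring order: the butanolide is the only ring and is closed once (step 3); the copy for the acyl half is photoisomerised and reopened (step 6), the other copy is kept.

## Route

**Step 1**
Reactants: 1 (2E)-hexadec-2-enal; 2 3-(trimethylsilyl)prop-2-ynal
Product: 3 (2E)-2-[(1S)-1-hydroxy-3-(trimethylsilyl)prop-2-yn-1-yl]hexadec-2-enal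
Conditions: (R)-proline (30 mol %), 2,6-lutidine (30 mol %), DMF, 4 °C, 48 h; 2 (1.5 equiv), 1 added slowly
Reagents that add atoms: none
Why: Proposed new method: (R)-proline turns 1 into a 1-amino-1,3-diene (dienamine) whose α-carbon adds to the Si face of the non-enolisable ynal 2 through the carboxylic-acid-directed Houk–List enamine-aldol transition state (this sets the carbinol centre, S), and base-assisted α-deprotonation/γ-protonation of the catalyst-bound β,γ-unsaturated iminium returns the double bond into conjugation as the thermodynamic E enal (chain trans to CHO), a formal Morita–Baylis–Hillman reaction of a β-alkyl enal; the closest known reaction type is the proline/imidazole Mannich (aza-MBH-type) reaction of β-substituted enals with N-aryl imino esters, here moved to an aldehyde acceptor, with hindered 2,6-lutidine in place of imidazole so that no amine adds to the ynal.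

**Step 2**
Reactants: 3 (2E)-2-[(1S)-1-hydroxy-3-(trimethylsilyl)prop-2-yn-1-yl]hexadec-2-enal
Product: 4 (2E)-2-[(1S)-1-hydroxy-3-(trimethylsilyl)prop-2-yn-1-yl]hexadec-2-enoic acid
Conditions: NaClO2, NaH2PO4, 2-methyl-2-butene, t-BuOH/H2O, 0 °C to rt
Reagents that add atoms: sodium chlorite, [Na+].[O-]Cl=O
Why: Pinnick oxidation takes only the aldehyde to the acid, the hypochlorite scavenger protects the alkene and alkyne, and the carbinol centre and E geometry are not touched.

**Step 3**
Reactants: 4 (2E)-2-[(1S)-1-hydroxy-3-(trimethylsilyl)prop-2-yn-1-yl]hexadec-2-enoic acid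
Product: 6 (3E,4S)-4-hydroxy-5-methylidene-3-tetradecylideneoxolan-2-one, via (2E)-2-[(1R)-1-hydroxyprop-2-yn-1-yl]hexadec-2-enoic acid 5 (not isolated)
Conditions: K2CO3 (1.5 equiv), MeOH, 0 °C; AcOH (3 equiv), evaporate; AuCl (5 mol %), MeCN, rt
Reagents that add atoms: none
Why: Methanolysis of the alkynyl–silicon bond frees the terminal alkyne, and gold(I)-catalysed 5-exo-dig cycloisomerisation of the 4-pentynoic acid (anti-oxyauration, protodeauration) gives the γ-methylene lactone; the stereocentre is unchanged in space (the descriptor changes only through CIP priorities).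

**Step 4**
Reactants: 6 (3E,4S)-4-hydroxy-5-methylidene-3-tetradecylideneoxolan-2-one
Product: 7 (3Z,4S)-4-hydroxy-5-methylidene-3-tetradecylideneoxolan-2-one
Conditions: hν (254 nm, quartz), degassed MeCN (5 mM), 20 °C, to the photostationary state; SiO2 separation, 6 recovered
Reagents that add atoms: none
Why: E/Z photoisomerisation of the α-alkylidene lactone chromophore gives a roughly 1:1 mixture without touching C4, and the recovered E isomer 6 is the alcohol partner of step 7, so both isomers are used.

**Step 5**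
Reactants: 7 (3Z,4S)-4-hydroxy-5-methylidene-3-tetradecylideneoxolan-2-one
Product: 8 (3Z,4S)-4-[(tert-butyldimethylsilyl)oxy]-5-methylidene-3-tetradecylideneoxolan-2-one
Conditions: TBSOTf, 2,6-lutidine, CH2Cl2, −78 °C
Reagents that add atoms: tert-butyldimethylsilyl trifluoromethanesulfonate (TBSOTf), CC(C)(C)[Si](C)(C)OS(=O)(=O)C(F)(F)F
Why: O-silylation with a silyl triflate and a non-nucleophilic base protects the alcohol without opening the enol lactone, which a nucleophilic base such as imidazole could do.

**Step 6**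
Reactants: 8 (3Z,4S)-4-[(tert-butyldimethylsilyl)oxy]-5-methylidene-3-tetradecylideneoxolan-2-one
Product: 9 (2Z)-2-[(1S)-1-[(tert-butyldimethylsilyl)oxy]-2-oxopropyl]hexadec-2-enoic acid
Conditions: LiOH (1.1 equiv), THF/H2O, 0 °C, 20 min; then 1 M HCl to pH 3–4
Reagents that add atoms: lithium hydroxide, [Li+].[OH-]
Why: Saponification of the enol lactone (an activated ester) is fast, the enolate leaving group tautomerises to the methyl ketone, and the short cold treatment with one equivalent of base leaves the α-silyloxy ketone centre and the Z alkene intact.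

**Step 7**
Reactants: 9 (2Z)-2-[(1S)-1-[(tert-butyldimethylsilyl)oxy]-2-oxopropyl]hexadec-2-enoic acid; 6 (3E,4S)-4-hydroxy-5-methylidene-3-tetradecylideneoxolan-2-one
Product: 10 (3E,4S)-5-methylidene-2-oxo-3-tetradecylideneoxolan-4-yl (2Z)-2-[(1S)-1-[(tert-butyldimethylsilyl)oxy]-2-oxopropyl]hexadec-2-enoate
Conditions: DIC, DMAP (0.2 equiv), CH2Cl2, 0 °C to rt
Reagents that add atoms: none
Why: Steglich esterification, as used for levulinoylation with γ-keto acids, joins the halves with retention at both carbinols; the acid has no free OH and the alcohol no free acid, so only the cross ester can form.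

**Step 8**
Reactants: 10 (3E,4S)-5-methylidene-2-oxo-3-tetradecylideneoxolan-4-yl (2Z)-2-[(1S)-1-[(tert-butyldimethylsilyl)oxy]-2-oxopropyl]hexadec-2-enoate
Product: 11 (3E,4S)-5-methylidene-2-oxo-3-tetradecylideneoxolan-4-yl (2Z)-2-[(1S)-1-hydroxy-2-oxopropyl]hexadec-2-enoate (CNP0377581.1)
Conditions: HF·pyridine, pyridine, THF, 0 °C to rt
Reagents that add atoms: none
Why: Buffered fluoride desilylation removes the TBS group under non-basic conditions, so the epimerisable acyloin, the ester and the enol lactone survive.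

## Compound list

1 | (2E)-hexadec-2-enal | CCCCCCCCCCCCC/C=C/C=O | starting material
2 | 3-(trimethylsilyl)prop-2-ynal | C[Si](C)(C)C#CC=O | starting material
3 | (2E)-2-[(1S)-1-hydroxy-3-(trimethylsilyl)prop-2-yn-1-yl]hexadec-2-enal | O=C/C(=C/CCCCCCCCCCCCC)[C@H](O)C#C[Si](C)(C)C | intermediate
4 | (2E)-2-[(1S)-1-hydroxy-3-(trimethylsilyl)prop-2-yn-1-yl]hexadec-2-enoic acid | OC(=O)/C(=C/CCCCCCCCCCCCC)[C@H](O)C#C[Si](C)(C)C | intermediate
5 | (2E)-2-[(1R)-1-hydroxyprop-2-yn-1-yl]hexadec-2-enoic acid | OC(=O)/C(=C/CCCCCCCCCCCCC)[C@H](O)C#C | intermediate (not isolated)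
6 | (3E,4S)-4-hydroxy-5-methylidene-3-tetradecylideneoxolan-2-one | C=C1OC(=O)/C(=C/CCCCCCCCCCCCC)[C@@H]1O | intermediate
7 | (3Z,4S)-4-hydroxy-5-methylidene-3-tetradecylideneoxolan-2-one | C=C1OC(=O)/C(=C\CCCCCCCCCCCCC)[C@@H]1O | intermediate
8 | (3Z,4S)-4-[(tert-butyldimethylsilyl)oxy]-5-methylidene-3-tetradecylideneoxolan-2-one | C=C1OC(=O)/C(=C\CCCCCCCCCCCCC)[C@@H]1O[Si](C)(C)C(C)(C)C | intermediate
9 | (2Z)-2-[(1S)-1-[(tert-butyldimethylsilyl)oxy]-2-oxopropyl]hexadec-2-enoic acid | OC(=O)/C(=C\CCCCCCCCCCCCC)[C@H](O[Si](C)(C)C(C)(C)C)C(C)=O | intermediate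
10 | (3E,4S)-5-methylidene-2-oxo-3-tetradecylideneoxolan-4-yl (2Z)-2-[(1S)-1-[(tert-butyldimethylsilyl)oxy]-2-oxopropyl]hexadec-2-enoate | C=C1OC(=O)/C(=C/CCCCCCCCCCCCC)[C@@H]1OC(=O)/C(=C\CCCCCCCCCCCCC)[C@H](O[Si](C)(C)C(C)(C)C)C(C)=O | intermediate
11 | (3E,4S)-5-methylidene-2-oxo-3-tetradecylideneoxolan-4-yl (2Z)-2-[(1S)-1-hydroxy-2-oxopropyl]hexadec-2-enoate | C=C1OC(=O)/C(=C/CCCCCCCCCCCCC)[C@@H]1OC(=O)/C(=C\CCCCCCCCCCCCC)[C@H](O)C(C)=O | target

## Step count and risks

Total steps: 8. Longest linear sequence: 8 (1 → 3 → 4 → 6 → 7 → 8 → 9 → 10 → 11; recovered 6 re-enters at step 7).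

**Step 1 (proposed new method).** The risks are enal self-condensation, amine addition to the ynal, and incomplete re-conjugation or low ee.

**Step 4 (photoisomerisation).** The risks are an unfavourable photostationary ratio, photodeconjugation of the Z isomer and damage to the enol ether. The fallback builds the Z alkene under kinetic control instead; it sets out from 2 and comes back at 7. Methyl hexadec-2-ynoate F1 (from 1-pentadecyne, n-BuLi, ClCO2Me) undergoes hydroalumination/aldol (DIBAL-H, NMO, THF, 0 °C; then 2), which places the chain cis to the ester, to give racemic methyl (2Z)-2-[1-hydroxy-3-(trimethylsilyl)prop-2-yn-1-yl]hexadec-2-enoate F2. Acylative kinetic resolution (chiral isothiourea catalyst, isobutyric anhydride, i-Pr2NEt) gives methyl (2Z)-2-[(1S)-1-hydroxy-3-(trimethylsilyl)prop-2-yn-1-yl]hexadec-2-enoate F3 beside methyl (2Z)-2-[(1R)-1-(2-methylpropanoyloxy)-3-(trimethylsilyl)prop-2-yn-1-yl]hexadec-2-enoate F4. LiOH converts F3 into (2Z)-2-[(1R)-1-hydroxyprop-2-yn-1-yl]hexadec-2-enoic acid F5, and AuCl in MeCN closes it to 7.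

**Step 7 (esterification).** Both partners are hindered, the activated γ-keto acid can fall back to its enol lactone, and DMAP can cause Z to E isomerisation. The fallback drops carboxyl activation and uses the enol lactone itself as the acyl donor; it sets out from 8 and comes back at 10. Silylated Z lactone 8 (2–3 equiv) is treated with 6 and a transesterification catalyst for enol esters (IMes carbene, 5 mol %, or a distannoxane) in toluene at rt; ring opening releases the methyl ketone and gives 10 directly. The excess of 8 suppresses self-acylation of 6, and no new compound is made on the way.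

## Further compounds

F1 | step 4 | methyl hexadec-2-ynoate | CCCCCCCCCCCCCC#CC(=O)OC
F2 | step 4 | methyl (2Z)-2-[1-hydroxy-3-(trimethylsilyl)prop-2-yn-1-yl]hexadec-2-enoate (racemic) | COC(=O)/C(=C\CCCCCCCCCCCCC)C(O)C#C[Si](C)(C)C
F3 | step 4 | methyl (2Z)-2-[(1S)-1-hydroxy-3-(trimethylsilyl)prop-2-yn-1-yl]hexadec-2-enoate | COC(=O)/C(=C\CCCCCCCCCCCCC)[C@H](O)C#C[Si](C)(C)C
F4 | step 4 | methyl (2Z)-2-[(1R)-1-(2-methylpropanoyloxy)-3-(trimethylsilyl)prop-2-yn-1-yl]hexadec-2-enoate | COC(=O)/C(=C\CCCCCCCCCCCCC)[C@@H](OC(=O)C(C)C)C#C[Si](C)(C)C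
F5 | step 4 | (2Z)-2-[(1R)-1-hydroxyprop-2-yn-1-yl]hexadec-2-enoic acid | OC(=O)/C(=C\CCCCCCCCCCCCC)[C@H](O)C#C
F0 | step 7 | none | none
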